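Ring C of the target (O1, C2, C3, C4, C4a, C8a) is the furan ring of a 2-arylbenzofuran plus one atom, C3, lodged between the B-ring-bearing C2 and the benzylic C4. The plan therefore cuts C2–C3 and C3–C4 at once. Dibromocarbene adds to the furan double bond of a benzofuran that already carries rings A and B with all their oxygens (three benzyl ethers, one methyl ether). The strained adduct expels bromide and opens to a 3-bromoflavylium salt. One operation thus enlarges the five-membered ring to ring C and leaves a bromine on C3 as the handle for the C3–O bond. Both stereocentres come afterwards from one dynamic kinetic reduction of the flavan-3-one.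

Key step: step 4

Remark on configuration: the target is (2R,3R) with H-2 and H-3 cis, which is the natural (−)-epi series.
Assumption on sourcing: 3,5-bis(benzyloxy)phenol, 3-(benzyloxy)-4-methoxybenzaldehyde and 3,4,5-tris(benzyloxy)benzoic acid are catalogue chemicals and are bought as such.
Assumption on step 7: the (R,R) catalyst is chosen by placing the aryl- and aryloxy-bearing C2 side of the ketone where the aryl group of an aryl ketone sits in the usual transition-state picture; this sense must be confirmed by correlation in the first run, and the (S,S) catalyst is the mirror-image remedy.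

Step 1
Reactants: 1 3,5-bis(benzyloxy)phenol
Product: 2 3,5-bis(benzyloxy)-2-iodophenol
Conditions: I2 (1 equiv), NaHCO3, THF–H2O, 0 °C, dark
Reagents that add atoms: iodine, II
Why: Electrophilic aromatic iodination of a phenol under bicarbonate conditions should go ortho to the hydroxyl group, because the two equivalent sites next to the small OH (each para to a benzyloxy group) are more open to the large iodine than the single site wedged between two benzyloxy groups, and one equivalent of iodine in the cold limits a second iodination.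

Step 2
Reactants: 3 3-(benzyloxy)-4-methoxybenzaldehyde
Product: 4 2-(benzyloxy)-4-ethynyl-1-methoxybenzene
Conditions: dimethyl (1-diazo-2-oxopropyl)phosphonate, K2CO3, MeOH, rt
Reagents that add atoms: dimethyl (1-diazo-2-oxopropyl)phosphonate, COP(=O)(OC)C(=[N+]=[N-])C(C)=O
Why: In this Seyferth–Gilbert homologation (Ohira–Bestmann variant), methanolysis frees the diazomethylphosphonate anion, which olefinates the non-enolisable aldehyde to a diazoalkene that loses N2 with a 1,2-hydrogen shift to give the terminal alkyne, under conditions harmless to both ethers.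

Step 3
Reactants: 2 3,5-bis(benzyloxy)-2-iodophenol; 4 2-(benzyloxy)-4-ethynyl-1-methoxybenzene
Product: 6 4,6-bis(benzyloxy)-2-[3-(benzyloxy)-4-methoxyphenyl]-1-benzofuran, via 2-alkynylphenol 5 (not isolated)
Conditions: PdCl2(PPh3)2 (cat.), CuI (cat.), Et3N, DMF, 60 °C, under argon
Reagents that add atoms: none
Why: Sonogashira coupling of the aryl iodide is followed in the same pot by metal-assisted 5-endo-dig addition of the neighbouring phenol to the alkyne (the standard o-iodophenol benzofuran annulation), and the ortho relation of OH and I in 2 places the benzyloxy groups at C4 and C6.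

Step 4
Reactants: 6 4,6-bis(benzyloxy)-2-[3-(benzyloxy)-4-methoxyphenyl]-1-benzofuran; 7 bromoform
Product: 9 5,7-bis(benzyloxy)-2-[3-(benzyloxy)-4-methoxyphenyl]-3-bromochromenylium bromide (5,7,3'-tris(benzyloxy)-3-bromo-4'-methoxyflavylium bromide), via gem-dibromocyclopropane adduct 8 (not isolated)
Conditions: CHBr3 (slow addition), KOtBu, toluene–hexane, −30 → 0 °C, under argon; then HBr (33% in AcOH, about 1 equiv), Et2O, −20 °C, salt filtered cold and used at once
Reagents that add atoms: bromoform 7, BrC(Br)Br (already listed among the reactants)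
Why: Potassium tert-butoxide removes HBr from bromoform by α-elimination, and the electrophilic singlet dibromocarbene adds in a concerted [2+1] cheletropic step to the furan C2=C3 bond of 6 to give the cis-fused gem-dibromocyclopropane 8. In 8 the bromide syn to the five-membered ring departs while the bond shared by the two rings (the old furan C2–C3 bond) breaks in a disrotatory two-electron electrocyclic opening (Woodward–Hoffmann–DePuy rule), pushed by the O1 lone pair and the 2-aryl group, so that the carbene carbon becomes C3, bonded to C2 and C4 of an aromatic benzopyrylium ion. The closest known reaction type is the Ciamician–Dennstedt-type dihalocarbene ring expansion, established for indoles (to 3-haloquinolines) and for benzofurans (to 3-halochromene derivatives). Ring C is therefore closed not by a cyclisation but by enlargement of the five-membered ring, in which a three-membered ring is closed by cycloaddition and its internal bond is then cleaved. No stereocentre is created for the target, since the two centres of racemic 8 are erased on aromatisation. The step needs chemoselectivity for one alkene over five benzene rings and three benzylic OCH2 groups, which the enol-ether character of that bond, reinforced by the 4,6-dialkoxy ring and the alkoxy-substituted 2-aryl group, should secure, while the cationic product resists a second carbene and the water-free medium with its anhydrous acid finish returns any alkoxide adduct to the salt and keeps ring C closed.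

Step 5
Reactants: 9 5,7-bis(benzyloxy)-2-[3-(benzyloxy)-4-methoxyphenyl]-3-bromochromenylium bromide
Product: 10 5,7-bis(benzyloxy)-2-[3-(benzyloxy)-4-methoxyphenyl]-3-bromo-4H-chromene
Conditions: NaBH4, MeCN, −20 → 0 °C
Reagents that add atoms: none
Why: In this hydride addition to a benzopyrylium cation, borohydride in an aprotic medium should attack the unsubstituted C4 rather than the aryl-bearing C2 and leave the C2=C3 bond conjugated with ring B, and partial attack at C2 would do no harm because that regioisomeric vinyl bromide converges on the same ketone in step 6.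

Step 6
Reactants: 10 5,7-bis(benzyloxy)-2-[3-(benzyloxy)-4-methoxyphenyl]-3-bromo-4H-chromene
Product: 13 (±)-5,7-bis(benzyloxy)-2-[3-(benzyloxy)-4-methoxyphenyl]chroman-3-one, via alkenyl pinacolboronate 11 (not isolated), via enol 12 (not isolated)
Conditions: B2pin2, PdCl2(dppf) (cat.), KOAc, 1,4-dioxane, 80 °C; then NaBO3·4H2O, THF–H2O, 0 °C → rt, under argon
Reagents that add atoms: bis(pinacolato)diboron, CC1(C)OB(OC1(C)C)B1OC(C)(C)C(C)(C)O1 (boryl group of 11); sodium perborate, [Na+].[O-]OB=O (oxygen on C3)
Why: Miyaura borylation of the alkenyl bromide avoids a 3-lithio species, which would expel the anti-disposed O1 phenoxide, and the mild perborate oxidation of the C–B bond (1,2-migration from boron to oxygen) should give enol 12, which tautomerises to the racemic and configurationally labile flavan-3-one.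

Step 7
Reactants: 13 (±)-5,7-bis(benzyloxy)-2-[3-(benzyloxy)-4-methoxyphenyl]chroman-3-one
Product: 14 (2R,3R)-5,7-bis(benzyloxy)-2-[3-(benzyloxy)-4-methoxyphenyl]chroman-3-ol
Conditions: RuCl[(R,R)-TsDPEN](p-cymene) (cat.), HCO2H–Et3N (5:2), CH2Cl2, 30 °C, under argon
Reagents that add atoms: none
Why: In this Noyori–Ikariya asymmetric transfer hydrogenation with dynamic kinetic resolution, a reaction type known for α-aryl cyclic ketones, C2 (benzylic and α to both C=O and O1) should racemise through the enol faster than reduction, while the chiral Ru–H selects the (2R)-ketone and delivers hydride to the C3 face opposite the 2-aryl group, which sets the 2,3-cis relation and with it both (2R) and (3R).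

Step 8
Reactants: 14 (2R,3R)-5,7-bis(benzyloxy)-2-[3-(benzyloxy)-4-methoxyphenyl]chroman-3-ol; 15 3,4,5-tris(benzyloxy)benzoic acid
Product: 16 (2R,3R)-5,7-bis(benzyloxy)-2-[3-(benzyloxy)-4-methoxyphenyl]chroman-3-yl 3,4,5-tris(benzyloxy)benzoate
Conditions: DCC, DMAP (cat.), CH2Cl2, 0 °C → rt
Reagents that add atoms: none
Why: Steglich esterification (carbodiimide activation with DMAP acyl transfer) forms only the O–acyl bond of the secondary alcohol, so neither the C3–O bond nor the C2 centre, which is no longer acidic, is disturbed.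

Step 9
Reactants: 16 (2R,3R)-5,7-bis(benzyloxy)-2-[3-(benzyloxy)-4-methoxyphenyl]chroman-3-yl 3,4,5-tris(benzyloxy)benzoate
Product: 17 4'-O-methylepicatechin-3-O-gallate, (2R,3R)-5,7-dihydroxy-2-(3-hydroxy-4-methoxyphenyl)chroman-3-yl 3,4,5-trihydroxybenzoate
Conditions: H2 (1 atm), 20% Pd(OH)2/C, THF–MeOH, rt
Reagents that add atoms: none
Why: Catalytic hydrogenolysis over Pearlman's catalyst should cleave all six aryl benzyl ethers under conditions that leave the ester, the methyl ether and the cyclic C2–O1 bond of catechin-type flavans intact, so both stereocentres are retained.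

Compound list
1 | 3,5-bis(benzyloxy)phenol | Oc1cc(OCc2ccccc2)cc(OCc2ccccc2)c1 | starting material
2 | 3,5-bis(benzyloxy)-2-iodophenol | Oc1cc(OCc2ccccc2)cc(OCc2ccccc2)c1I | intermediate
3 | 3-(benzyloxy)-4-methoxybenzaldehyde (O-benzylisovanillin) | COc1ccc(C=O)cc1OCc1ccccc1 | starting material
4 | 2-(benzyloxy)-4-ethynyl-1-methoxybenzene | COc1ccc(C#C)cc1OCc1ccccc1 | intermediate
5 | 3,5-bis(benzyloxy)-2-{[3-(benzyloxy)-4-methoxyphenyl]ethynyl}phenol (not isolated) | COc1ccc(C#Cc2c(O)cc(OCc3ccccc3)cc2OCc2ccccc2)cc1OCc1ccccc1 | intermediate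
6 | 4,6-bis(benzyloxy)-2-[3-(benzyloxy)-4-methoxyphenyl]-1-benzofuran | COc1ccc(-c2cc3c(OCc4ccccc4)cc(OCc4ccccc4)cc3o2)cc1OCc1ccccc1 | intermediate
7 | bromoform | BrC(Br)Br | starting material
8 | (±)-4,6-bis(benzyloxy)-1a-[3-(benzyloxy)-4-methoxyphenyl]-1,1-dibromo-1a,6b-dihydro-1H-cyclopropa[b][1]benzofuran, cis-fused, racemic, one enantiomer drawn (not isolated) | COc1ccc([C@]23Oc4cc(OCc5ccccc5)cc(OCc5ccccc5)c4[C@H]2C3(Br)Br)cc1OCc1ccccc1 | intermediate
9 | 5,7-bis(benzyloxy)-2-[3-(benzyloxy)-4-methoxyphenyl]-3-bromochromenylium bromide (5,7,3'-tris(benzyloxy)-3-bromo-4'-methoxyflavylium bromide) | COc1ccc(-c2[o+]c3cc(OCc4ccccc4)cc(OCc4ccccc4)c3cc2Br)cc1OCc1ccccc1.[Br-] | intermediate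
10 | 5,7-bis(benzyloxy)-2-[3-(benzyloxy)-4-methoxyphenyl]-3-bromo-4H-chromene | COc1ccc(C2=C(Br)Cc3c(OCc4ccccc4)cc(OCc4ccccc4)cc3O2)cc1OCc1ccccc1 | intermediate
11 | 2-{5,7-bis(benzyloxy)-2-[3-(benzyloxy)-4-methoxyphenyl]-4H-chromen-3-yl}-4,4,5,5-tetramethyl-1,3,2-dioxaborolane (not isolated) | COc1ccc(C2=C(B3OC(C)(C)C(C)(C)O3)Cc3c(OCc4ccccc4)cc(OCc4ccccc4)cc3O2)cc1OCc1ccccc1 | intermediate
12 | 5,7-bis(benzyloxy)-2-[3-(benzyloxy)-4-methoxyphenyl]-4H-chromen-3-ol, enol form (not isolated) | COc1ccc(C2=C(O)Cc3c(OCc4ccccc4)cc(OCc4ccccc4)cc3O2)cc1OCc1ccccc1 | intermediate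
13 | (±)-5,7-bis(benzyloxy)-2-[3-(benzyloxy)-4-methoxyphenyl]chroman-3-one, racemic, C2 labile and left undefined | COc1ccc(C2Oc3cc(OCc4ccccc4)cc(OCc4ccccc4)c3CC2=O)cc1OCc1ccccc1 | intermediate
14 | (2R,3R)-5,7-bis(benzyloxy)-2-[3-(benzyloxy)-4-methoxyphenyl]chroman-3-ol, 2,3-cis | COc1ccc([C@H]2Oc3cc(OCc4ccccc4)cc(OCc4ccccc4)c3C[C@H]2O)cc1OCc1ccccc1 | intermediate
15 | 3,4,5-tris(benzyloxy)benzoic acid | OC(=O)c1cc(OCc2ccccc2)c(OCc2ccccc2)c(OCc2ccccc2)c1 | starting material
16 | (2R,3R)-5,7-bis(benzyloxy)-2-[3-(benzyloxy)-4-methoxyphenyl]chroman-3-yl 3,4,5-tris(benzyloxy)benzoate | COc1ccc([C@H]2Oc3cc(OCc4ccccc4)cc(OCc4ccccc4)c3C[C@H]2OC(=O)c2cc(OCc3ccccc3)c(OCc3ccccc3)c(OCc3ccccc3)c2)cc1OCc1ccccc1 | intermediate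
17 | 4'-O-methylepicatechin-3-O-gallate, (2R,3R) | COc1ccc([C@H]2Oc3cc(O)cc(O)c3C[C@H]2OC(=O)c2cc(O)c(O)c(O)c2)cc1O | target

Total step count: 9.
Longest linear sequence: 8 steps (step 1 or step 2, then steps 3 to 9).

Steps most likely to fail

1. **Step 4 (carbene insertion).**
   - The nascent cation may be captured irreversibly by the tribromomethyl anion or by alkoxide.
   - The carbene may insert into benzylic ether C–H bonds.
   - The cation may lose a benzyl group to its own bromide.
   - Addition to the aryl-conjugated trisubstituted alkene may simply be slow.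

   The fallback builds ring C by an established flavene route. It sets out from 3 and comes back at 13. Claisen–Schmidt condensation of 3 with purchased 1-[2,4-bis(benzyloxy)-6-hydroxyphenyl]ethanone (KOH, EtOH, rt) should give the (E)-2'-hydroxychalcone F1. Borohydride reduction with cyclodehydration in the same operation (NaBH4, THF–EtOH, reflux, then AcOH) should give the racemic flav-3-ene F2. Hydroboration–oxidation (BH3·THF, then H2O2/NaOH) should place boron on C3, anti to the 2-aryl group, and give the racemic 2,3-trans-flavan-3-ol F3. Dess–Martin oxidation (CH2Cl2, rt) then leads to 13.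

2. **Step 6 (borylation–oxidation).**
   - Oxidative addition at the tetrasubstituted bromo enol ether may be sluggish.
   - The electron-rich alkenyl boronate may undergo protodeborylation.
   - The enolisable ketone may be over-oxidised by the peroxide.

   The fallback gives up the halogen handle and brings the oxygen in by hydroboration. It sets out from 10 and comes back at 13. Radical hydrodebromination (Bu3SnH, AIBN, toluene, 80 °C) should give the 2-aryl-4H-chromene F4. Hydroboration–oxidation (BH3·THF, then H2O2/NaOH) should put boron on C3, which is β to O1 and remote from the aryl-bearing C2, and lead to the racemic 2,3-trans-flavan-3-ol F3. Dess–Martin oxidation then gives 13.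

3. **Step 7 (dynamic kinetic reduction).**
   - The catalyst may discriminate poorly between the two ketone enantiomers.
   - The sense of induction may be opposite to the one assumed.
   - Reduction may outrun racemisation at C2.
   - The cis selectivity may erode.

   The fallback separates relative from absolute control. It sets out from 13 and comes back at 14. L-Selectride (THF, −78 °C) should deliver hydride opposite the 2-aryl group and give the racemic cis alcohol, that is 14 together with its (2S,3S) enantiomer F5. Esterification with (S)-O-methylmandelic acid (DCC, DMAP, CH2Cl2, 0 °C) should give the (2R,3R) mandelate ester F6 and the (2S,3S) mandelate ester F7. These are separated by chromatography or crystallisation. Saponification of F6 (LiOH, THF–H2O, rt) returns 14.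

Further compounds
F1 | step 4 | (E)-1-[2,4-bis(benzyloxy)-6-hydroxyphenyl]-3-[3-(benzyloxy)-4-methoxyphenyl]prop-2-en-1-one | COc1ccc(/C=C/C(=O)c2c(O)cc(OCc3ccccc3)cc2OCc2ccccc2)cc1OCc1ccccc1
F2 | step 4 | (±)-5,7-bis(benzyloxy)-2-[3-(benzyloxy)-4-methoxyphenyl]-2H-chromene (racemic, C2 left undefined) | COc1ccc(C2C=Cc3c(OCc4ccccc4)cc(OCc4ccccc4)cc3O2)cc1OCc1ccccc1
F3 | step 4 | (±)-2,3-trans-5,7-bis(benzyloxy)-2-[3-(benzyloxy)-4-methoxyphenyl]chroman-3-ol (racemic, (2R,3S) enantiomer drawn) | COc1ccc([C@H]2Oc3cc(OCc4ccccc4)cc(OCc4ccccc4)c3C[C@@H]2O)cc1OCc1ccccc1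
F4 | step 6 | 5,7-bis(benzyloxy)-2-[3-(benzyloxy)-4-methoxyphenyl]-4H-chromene | COc1ccc(C2=CCc3c(OCc4ccccc4)cc(OCc4ccccc4)cc3O2)cc1OCc1ccccc1
F5 | step 7 | (2S,3S)-5,7-bis(benzyloxy)-2-[3-(benzyloxy)-4-methoxyphenyl]chroman-3-ol (enantiomer of 14, formed with 14 as the racemate) | COc1ccc([C@@H]2Oc3cc(OCc4ccccc4)cc(OCc4ccccc4)c3C[C@@H]2O)cc1OCc1ccccc1
F6 | step 7 | (2R,3R)-5,7-bis(benzyloxy)-2-[3-(benzyloxy)-4-methoxyphenyl]chroman-3-yl (S)-2-methoxy-2-phenylacetate | COc1ccc([C@H]2Oc3cc(OCc4ccccc4)cc(OCc4ccccc4)c3C[C@H]2OC(=O)[C@@H](OC)c2ccccc2)cc1OCc1ccccc1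
F7 | step 7 | (2S,3S)-5,7-bis(benzyloxy)-2-[3-(benzyloxy)-4-methoxyphenyl]chroman-3-yl (S)-2-methoxy-2-phenylacetate | COc1ccc([C@@H]2Oc3cc(OCc4ccccc4)cc(OCc4ccccc4)c3C[C@@H]2OC(=O)[C@@H](OC)c2ccccc2)cc1OCc1ccccc1
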